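**Plan**

1. Labels: lactone C1(=O)–C2H2–C3H(OO)–C4(Me)(O)–C5H2–C6(Me)(OO), side chain C7–C16, C6a = the methyl carbon on C6; O1 (on C6) and O2 (on C3) are the peroxide oxygens.
2. Retrosynthesis: first C6a–H (C6a is carried as CH2–O, then CH2–I); then C2–C3 of the γ-lactone, by reopening it to a C4 acetate and tying C3 back to the C6a oxygen in a 2,3,5-trioxabicyclo[2.2.2]octane; then C3–O2, C3–O(C6a) and C6–O1 (H2O2 on an epoxide next to an acetal), C5–C6 (alkenyl Grignard + epoxide) and C11=C12 (Julia–Kocienski).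
3. What makes the key event possible: C3 lies between the ring peroxide oxygen O2, whose lone pair supports a cation at C3, and quaternary C4 (no β-hydrogen), whose oxygen holds the C1–C2 unit one atom away from C3.
4. Forward: the chain is joined first (side chain, then C5–C6), the trioxane bicycle is built on it, the key step sets the 1,2-dioxane ring free from the bicycle and closes the lactone ring in the same operation, and removal of the C6a oxygen ends the route.
5. Stereochemistry: C8 from (R)-citronellal; C4 from (R)-2-methylglycidol; C6 from a ligand-controlled hydroxyl-directed epoxidation followed by opening with inversion; C3 in the key step (cis fusion forced by the tether, attack anti to the leaving oxygen); both E alkenes from cross-metathesis and Julia–Kocienski olefination.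

Key step: step 14

Assumption: in step 11 the bis-hydroxamic acid ligand is used as the antipode that is matched with the (S)-carbinol and delivers oxygen to the alkene face giving the (S)-oxirane; the route is written for this combination.

**Route**

Step 1
Reactants: 1 styrene; 2 pent-4-en-1-ol
Product: 3 (4E)-5-phenylpent-4-en-1-ol
Conditions: second-generation Grubbs catalyst RuCl2(H2IMes)(PCy3)(=CHPh) (2 mol %), styrene (3 equiv), CH2Cl2, 40 °C
Reagents that add atoms: none
Why: Olefin cross-metathesis of a terminal alkene with excess styrene should give the cross product, and the styrenyl double bond forms as the thermodynamically preferred E isomer.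

Step 2
Reactants: 3 (4E)-5-phenylpent-4-en-1-ol
Product: 4 1-phenyl-5-{[(4E)-5-phenylpent-4-en-1-yl]sulfanyl}-1H-tetrazole
Conditions: 1-phenyl-1H-tetrazole-5-thiol, PPh3, DIAD, THF, 0 °C → rt
Reagents that add atoms: 1-phenyl-1H-tetrazole-5-thiol, Sc1nnnn1-c1ccccc1
Why: Mitsunobu reaction, in which the acidic heteroaryl thiol displaces the activated primary alcohol to give the sulfide needed for a Julia–Kocienski olefination.

Step 3
Reactants: 4 1-phenyl-5-{[(4E)-5-phenylpent-4-en-1-yl]sulfanyl}-1H-tetrazole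
Product: 5 1-phenyl-5-{[(4E)-5-phenylpent-4-en-1-yl]sulfonyl}-1H-tetrazole
Conditions: H2O2 (30 % aq), (NH4)6Mo7O24·4H2O (10 mol %), EtOH, 0 °C → rt
Reagents that add atoms: hydrogen peroxide, OO
Why: Molybdate-catalysed oxidation with H2O2 takes the sulfide to the sulfone and should leave the styrene unepoxidised.

Step 4
Reactants: 6 (R)-citronellal, (3R)-3,7-dimethyloct-6-enal
Product: 7 (4R)-4,8-dimethylnon-7-en-1-yne
Conditions: dimethyl (1-diazo-2-oxopropyl)phosphonate, K2CO3, MeOH, 0 °C → rt
Reagents that add atoms: dimethyl (1-diazo-2-oxopropyl)phosphonate, COP(=O)(OC)C(=[N+]=[N-])C(C)=O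
Why: Ohira–Bestmann (Seyferth–Gilbert) homologation turns the aldehyde into the terminal alkyne under mild base, and the stereocenter, which is not alpha to the carbonyl, is untouched.

Step 5
Reactants: 7 (4R)-4,8-dimethylnon-7-en-1-yne
Product: 9 (4R)-2-bromo-4,8-dimethylnona-1,7-diene, via alkenylborane 8 (not isolated)
Conditions: 9-bromo-9-borabicyclo[3.3.1]nonane, CH2Cl2, 0 °C → rt; then AcOH, 0 °C
Reagents that add atoms: 9-bromo-9-borabicyclo[3.3.1]nonane, BrB1C2CCCC1CCC2
Why: Haloboration adds B–Br syn across the terminal alkyne with bromine on the internal carbon, and protonolysis of the alkenyl–boron bond leaves the 2-bromo-1-alkene; the trisubstituted alkene should not react because the reagent has no B–H bond.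

Step 6
Reactants: 9 (4R)-2-bromo-4,8-dimethylnona-1,7-diene
Product: 11 (4R)-6-bromo-4-methylhept-6-enal, via ozonide 10 (not isolated)
Conditions: O3 (1 equiv, dye end-point), CH2Cl2, −78 °C; then PPh3, −78 °C → rt
Reagents that add atoms: ozone, O=[O+][O-]
Why: Ozonolysis with one equivalent of ozone cleaves the electron-rich trisubstituted alkene far faster than the electron-poor 2-bromoalkene, and reductive work-up gives the aldehyde (future C11).

Step 7
Reactants: 11 (4R)-6-bromo-4-methylhept-6-enal; 5 1-phenyl-5-{[(4E)-5-phenylpent-4-en-1-yl]sulfonyl}-1H-tetrazole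
Product: 13 [(1E,5E,9R)-11-bromo-9-methyldodeca-1,5,11-trien-1-yl]benzene, via metalated sulfone 12 (not isolated)
Conditions: 5, KN(SiMe3)2, DME, −78 °C; then 11, −78 °C → rt
Reagents that add atoms: none
Why: Julia–Kocienski olefination, in which addition of the metalated phenyltetrazolyl sulfone to the unbranched aldehyde, Smiles rearrangement and loss of SO2 should give the C11=C12 double bond as the E isomer.

Step 8
Reactants: 13 [(1E,5E,9R)-11-bromo-9-methyldodeca-1,5,11-trien-1-yl]benzene; 14 (R)-2-methylglycidol, [(2R)-2-methyloxiran-2-yl]methanol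
Product: 17 (2S,6R,9E,13E)-2,6-dimethyl-4-methylidene-14-phenyltetradeca-9,13-diene-1,2-diol, via alkenyl Grignard reagent 15 (not isolated), via magnesium alkoxide 16 (not isolated)
Conditions: 13, Mg, THF, 45 °C; 14, i-PrMgCl (1 equiv), THF, −40 °C; both combined, CuI (10 mol %), −40 → 0 °C; aq NH4Cl
Reagents that add atoms: none
Why: Copper-catalysed opening of the 2,2-disubstituted epoxide by the alkenyl Grignard reagent at its CH2 carbon forms C5–C6, and because no bond to the quaternary carbon is touched C4 keeps the configuration of 14 (descriptor S in the product).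

Step 9
Reactants: 17 (2S,6R,9E,13E)-2,6-dimethyl-4-methylidene-14-phenyltetradeca-9,13-diene-1,2-diol
Product: 18 (2S,6R,9E,13E)-2-hydroxy-2,6-dimethyl-4-methylidene-14-phenyltetradeca-9,13-dienal
Conditions: SO3·pyridine, DMSO, i-Pr2NEt, CH2Cl2, 0 °C
Reagents that add atoms: none
Why: Parikh–Doering oxidation takes only the primary alcohol to the aldehyde, since the tertiary alcohol cannot be oxidised and these conditions do not cleave a 1,2-diol.

Step 10
Reactants: 18 (2S,6R,9E,13E)-2-hydroxy-2,6-dimethyl-4-methylidene-14-phenyltetradeca-9,13-dienal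
Product: 19 (2S,6R,9E,13E)-1,1-dimethoxy-2,6-dimethyl-4-methylidene-14-phenyltetradeca-9,13-dien-2-ol
Conditions: HC(OMe)3, PPTS (cat.), MeOH, rt
Reagents that add atoms: trimethyl orthoformate, COC(OC)OC
Why: Acid-catalysed acetalisation with the orthoformate masks the aldehyde (future C3) at the oxidation level needed later and leaves the tertiary hydroxyl free to direct the next step.

Step 11
Reactants: 19 (2S,6R,9E,13E)-1,1-dimethoxy-2,6-dimethyl-4-methylidene-14-phenyltetradeca-9,13-dien-2-ol
Product: 20 (2S)-1,1-dimethoxy-2-methyl-3-{(2S)-2-[(2R,5E,9E)-2-methyl-10-phenyldeca-5,9-dien-1-yl]oxiran-2-yl}propan-2-ol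
Conditions: Hf(OtBu)4 (10 mol %), N,N'-dihydroxy-N,N'-bis(diphenylacetyl)-trans-cyclohexane-1,2-diamine (12 mol %, matched antipode), cumene hydroperoxide (1.5 equiv), DMPU (20 mol %), 4 Å MS, toluene, 0 °C
Reagents that add atoms: cumene hydroperoxide, CC(C)(OO)c1ccccc1
Why: Hydroxyl-directed asymmetric epoxidation, in which the hafnium-bound tertiary homoallylic alkoxide delivers the peroxide oxygen only to the nearby 1,1-disubstituted alkene (the remote E alkene and the styrene have no directing group) and the chiral bis-hydroxamic acid ligand selects the face, setting the C6 oxirane centre as S.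

Step 12
Reactants: 20 (2S)-1,1-dimethoxy-2-methyl-3-{(2S)-2-[(2R,5E,9E)-2-methyl-10-phenyldeca-5,9-dien-1-yl]oxiran-2-yl}propan-2-ol
Product: 22 (1R,4S,8S)-8-methyl-1-[(2R,5E,9E)-2-methyl-10-phenyldeca-5,9-dien-1-yl]-2,3,5-trioxabicyclo[2.2.2]octan-8-ol, via tertiary hydroperoxide 21 (not isolated)
Conditions: H2O2 (anhydrous, in Et2O, 10 equiv), H3PMo12O40 (5 mol %), Et2O, 0 °C → rt; aqueous wash; then CSA (cat.), 4 Å MS, CH2Cl2, rt
Reagents that add atoms: hydrogen peroxide, OO
Why: Acid-catalysed perhydrolysis of the 2,2-disubstituted epoxide, in which H2O2 attacks the tertiary carbon from the rear (Walden inversion, C6 becomes R) and the resulting β-hydroxy hydroperoxide condenses with the neighbouring acetal, as β-hydroxy hydroperoxides do with aldehydes, to a 1,2,4-trioxane that here is bicyclic and already contains the C3–O2 and C6–O1 bonds of the 1,2-dioxane.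

Step 13
Reactants: 22 (1R,4S,8S)-8-methyl-1-[(2R,5E,9E)-2-methyl-10-phenyldeca-5,9-dien-1-yl]-2,3,5-trioxabicyclo[2.2.2]octan-8-ol
Product: 23 (1R,4S,8S)-8-methyl-1-[(2R,5E,9E)-2-methyl-10-phenyldeca-5,9-dien-1-yl]-2,3,5-trioxabicyclo[2.2.2]octan-8-yl acetate
Conditions: Ac2O, DMAP, pyridine, CH2Cl2, rt → 40 °C
Reagents that add atoms: acetic anhydride, CC(=O)OC(C)=O
Why: DMAP-catalysed acylation of the only free (tertiary) hydroxyl places the two carbons C1 and C2 on the C4 oxygen.

Step 14
Reactants: 23 (1R,4S,8S)-8-methyl-1-[(2R,5E,9E)-2-methyl-10-phenyldeca-5,9-dien-1-yl]-2,3,5-trioxabicyclo[2.2.2]octan-8-yl acetate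
Product: 26 (3R,4aS,7aS)-3-(hydroxymethyl)-4a-methyl-3-[(2R,5E,9E)-2-methyl-10-phenyldeca-5,9-dien-1-yl]tetrahydro-3H-furo[3,2-c][1,2]dioxin-6(4H)-one, via silyl ketene acetal 24 (not isolated), via trimethylsilyl ether 25 (not isolated)
Conditions: TMSOTf (3 equiv), i-Pr2NEt (1.5 equiv), CH2Cl2 (0.01 M), −78 → −20 °C; then citric acid, MeOH, 0 °C
Reagents that add atoms: none
Why: Proposed new method: TMSOTf and i-Pr2NEt should turn the C4 acetate into its O-silyl ketene acetal 24, while excess TMSOTf silylates the most basic acetal oxygen (the ether oxygen on C6a) and ionises its bond to C3, giving a 1,2-dioxan-3-ylium (peroxycarbenium) ion that is stabilised by the ring peroxide oxygen O2 and is trapped by the ketene-acetal carbon (future C2), the silyl group ending on the C6a oxygen (25). The closest known reaction types are the intermolecular Lewis-acid-mediated addition of silyl ketene acetals and enol ethers to peroxycarbenium ions made from 3-alkoxy-1,2-dioxolanes and 3-alkoxy-1,2-dioxanes, and the one-flask silyl triflate/amine enol-silane formation with Mukaiyama-type addition of esters to acetals; new here are the intramolecular capture and the bicyclic trioxane as the source of the cation. The γ-lactone closes in a 5-(enolendo)-exo-trig mode, formally disfavoured for enolates but expected to be feasible for a neutral ketene acetal that can twist about its C1–O bond and meets a very electrophilic cation on the adjacent carbon (butenolide-forming aldol closures of α-acyloxy carbonyl compounds are of the same mode); the 1,2-dioxane ring is not made here but set free from the bicycle as the C3–O(C6a) bond breaks. The new stereocenter C3 is controlled by the two-atom tether from the C4 oxygen, which allows only the cis-fused product, and in 23 the acetoxy group lies on the side of the peroxide bridge, anti to the C3–O bond that leaves, so C2 can arrive from the rear. The step needs cleavage of the C3–O(ether) bond and not of C3–O2 (secured by the higher Lewis basicity of the ether oxygen and by the rear-side position of the nucleophile), no proton loss from the cation (C4 is quaternary) and ring closure ahead of intermolecular reaction (high dilution).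

Step 15
Reactants: 26 (3R,4aS,7aS)-3-(hydroxymethyl)-4a-methyl-3-[(2R,5E,9E)-2-methyl-10-phenyldeca-5,9-dien-1-yl]tetrahydro-3H-furo[3,2-c][1,2]dioxin-6(4H)-one
Product: 28 (3R,4aS,7aS)-3-(iodomethyl)-4a-methyl-3-[(2R,5E,9E)-2-methyl-10-phenyldeca-5,9-dien-1-yl]tetrahydro-3H-furo[3,2-c][1,2]dioxin-6(4H)-one, via triflate 27 (not isolated)
Conditions: Tf2O, 2,6-lutidine, CH2Cl2, −78 °C; then n-Bu4NI, −78 °C → rt
Reagents that add atoms: tetrabutylammonium iodide, CCCC[N+](CCCC)(CCCC)CCCC.[I-]
Why: Triflation of the only hydroxyl (primary, neopentyl-like) and SN2 displacement of the triflate by iodide at low temperature should give the iodide without touching lactone or peroxide.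

Step 16
Reactants: 28 (3R,4aS,7aS)-3-(iodomethyl)-4a-methyl-3-[(2R,5E,9E)-2-methyl-10-phenyldeca-5,9-dien-1-yl]tetrahydro-3H-furo[3,2-c][1,2]dioxin-6(4H)-one
Product: 29 (3R,4aS,7aS)-3,4a-dimethyl-3-[(2R,5E,9E)-2-methyl-10-phenyldeca-5,9-dien-1-yl]tetrahydro-3H-furo[3,2-c][1,2]dioxin-6(4H)-one (CNP0365311.2)
Conditions: Bu3SnH (5 equiv, 1 M), Et3B (cat.), air, toluene, 0 °C
Reagents that add atoms: none
Why: Radical-chain reduction of a β-iodo dialkyl peroxide by Bu3SnH, in which at high stannane concentration and low temperature hydrogen transfer to the primary radical should outrun its attack on the peroxide oxygen, leaving the C6 methyl group.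

**Compound list**

1 | styrene | C=Cc1ccccc1 | starting material
2 | pent-4-en-1-ol | OCCCC=C | starting material
3 | (4E)-5-phenylpent-4-en-1-ol | OCCC/C=C/c1ccccc1 | intermediate
4 | 1-phenyl-5-{[(4E)-5-phenylpent-4-en-1-yl]sulfanyl}-1H-tetrazole | S(CCC/C=C/c1ccccc1)c1nnnn1-c1ccccc1 | intermediate
5 | 1-phenyl-5-{[(4E)-5-phenylpent-4-en-1-yl]sulfonyl}-1H-tetrazole | O=S(=O)(CCC/C=C/c1ccccc1)c1nnnn1-c1ccccc1 | intermediate
6 | (R)-citronellal, (3R)-3,7-dimethyloct-6-enal | C[C@H](CCC=C(C)C)CC=O | starting material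
7 | (4R)-4,8-dimethylnon-7-en-1-yne | C[C@H](CCC=C(C)C)CC#C | intermediate
8 | 9-[(1Z,4R)-2-bromo-4,8-dimethylnona-1,7-dien-1-yl]-9-borabicyclo[3.3.1]nonane (not isolated) | C[C@H](CCC=C(C)C)C/C(Br)=C/B1C2CCCC1CCC2 | intermediate
9 | (4R)-2-bromo-4,8-dimethylnona-1,7-diene | C[C@H](CCC=C(C)C)CC(Br)=C | intermediate
10 | 5-[(3R)-5-bromo-3-methylhex-5-en-1-yl]-3,3-dimethyl-1,2,4-trioxolane, both epimers at the ring carbon (not isolated) | C[C@H](CCC1OOC(C)(C)O1)CC(Br)=C | intermediate
11 | (4R)-6-bromo-4-methylhept-6-enal | C[C@H](CCC=O)CC(Br)=C | intermediate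
12 | potassium salt of 5, deprotonated at the carbon next to sulfur (not isolated) | [K+].O=S(=O)([CH-]CC/C=C/c1ccccc1)c1nnnn1-c1ccccc1 | intermediate
13 | [(1E,5E,9R)-11-bromo-9-methyldodeca-1,5,11-trien-1-yl]benzene | C[C@H](CC/C=C/CC/C=C/c1ccccc1)CC(Br)=C | intermediate
14 | (R)-2-methylglycidol, [(2R)-2-methyloxiran-2-yl]methanol | C[C@@]1(CO)CO1 | starting material
15 | bromo[(4R,7E,11E)-4-methyl-12-phenyldodeca-1,7,11-trien-2-yl]magnesium (not isolated) | C[C@H](CC/C=C/CC/C=C/c1ccccc1)CC(=C)[Mg]Br | intermediate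
16 | chloromagnesium alkoxide of 14 (not isolated) | C[C@@]1(CO[Mg]Cl)CO1 | intermediate
17 | (2S,6R,9E,13E)-2,6-dimethyl-4-methylidene-14-phenyltetradeca-9,13-diene-1,2-diol | C[C@H](CC/C=C/CC/C=C/c1ccccc1)CC(=C)C[C@](C)(O)CO | intermediate
18 | (2S,6R,9E,13E)-2-hydroxy-2,6-dimethyl-4-methylidene-14-phenyltetradeca-9,13-dienal | C[C@H](CC/C=C/CC/C=C/c1ccccc1)CC(=C)C[C@](C)(O)C=O | intermediate
19 | (2S,6R,9E,13E)-1,1-dimethoxy-2,6-dimethyl-4-methylidene-14-phenyltetradeca-9,13-dien-2-ol | C[C@H](CC/C=C/CC/C=C/c1ccccc1)CC(=C)C[C@](C)(O)C(OC)OC | intermediate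
20 | (2S)-1,1-dimethoxy-2-methyl-3-{(2S)-2-[(2R,5E,9E)-2-methyl-10-phenyldeca-5,9-dien-1-yl]oxiran-2-yl}propan-2-ol | C[C@H](CC/C=C/CC/C=C/c1ccccc1)C[C@@]1(CO1)C[C@](C)(O)C(OC)OC | intermediate
21 | (2S,4R,6R,9E,13E)-4-hydroperoxy-4-(hydroxymethyl)-1,1-dimethoxy-2,6-dimethyl-14-phenyltetradeca-9,13-dien-2-ol (not isolated) | C[C@H](CC/C=C/CC/C=C/c1ccccc1)C[C@@](CO)(OO)C[C@](C)(O)C(OC)OC | intermediate
22 | (1R,4S,8S)-8-methyl-1-[(2R,5E,9E)-2-methyl-10-phenyldeca-5,9-dien-1-yl]-2,3,5-trioxabicyclo[2.2.2]octan-8-ol | C[C@H](CC/C=C/CC/C=C/c1ccccc1)C[C@@]12CO[C@@H](OO1)[C@@](C)(O)C2 | intermediate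
23 | (1R,4S,8S)-8-methyl-1-[(2R,5E,9E)-2-methyl-10-phenyldeca-5,9-dien-1-yl]-2,3,5-trioxabicyclo[2.2.2]octan-8-yl acetate | C[C@H](CC/C=C/CC/C=C/c1ccccc1)C[C@@]12CO[C@@H](OO1)[C@@](C)(OC(C)=O)C2 | intermediate
24 | O-trimethylsilyl ketene acetal of 23, (1R,4S,8S)-8-methyl-1-[(2R,5E,9E)-2-methyl-10-phenyldeca-5,9-dien-1-yl]-8-({1-[(trimethylsilyl)oxy]ethenyl}oxy)-2,3,5-trioxabicyclo[2.2.2]octane (not isolated) | C[C@H](CC/C=C/CC/C=C/c1ccccc1)C[C@@]12CO[C@@H](OO1)[C@@](C)(OC(=C)O[Si](C)(C)C)C2 | intermediate
25 | trimethylsilyl ether of 26 (not isolated) | C[C@H](CC/C=C/CC/C=C/c1ccccc1)C[C@]1(CO[Si](C)(C)C)C[C@]2(C)OC(=O)C[C@@H]2OO1 | intermediate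
26 | (3R,4aS,7aS)-3-(hydroxymethyl)-4a-methyl-3-[(2R,5E,9E)-2-methyl-10-phenyldeca-5,9-dien-1-yl]tetrahydro-3H-furo[3,2-c][1,2]dioxin-6(4H)-one | C[C@H](CC/C=C/CC/C=C/c1ccccc1)C[C@]1(CO)C[C@]2(C)OC(=O)C[C@@H]2OO1 | intermediate
27 | trifluoromethanesulfonate of 26 (not isolated) | C[C@H](CC/C=C/CC/C=C/c1ccccc1)C[C@]1(COS(=O)(=O)C(F)(F)F)C[C@]2(C)OC(=O)C[C@@H]2OO1 | intermediate
28 | (3R,4aS,7aS)-3-(iodomethyl)-4a-methyl-3-[(2R,5E,9E)-2-methyl-10-phenyldeca-5,9-dien-1-yl]tetrahydro-3H-furo[3,2-c][1,2]dioxin-6(4H)-one | C[C@H](CC/C=C/CC/C=C/c1ccccc1)C[C@]1(CI)C[C@]2(C)OC(=O)C[C@@H]2OO1 | intermediate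
29 | (3R,4aS,7aS)-3,4a-dimethyl-3-[(2R,5E,9E)-2-methyl-10-phenyldeca-5,9-dien-1-yl]tetrahydro-3H-furo[3,2-c][1,2]dioxin-6(4H)-one | C[C@H](CC/C=C/CC/C=C/c1ccccc1)C[C@]1(C)C[C@]2(C)OC(=O)C[C@@H]2OO1 | target

**Totals**

Total step count: 16.
Longest linear sequence: 13 steps (steps 4–16 from (R)-citronellal; the branch from styrene, steps 1–3 and 7–16, is equally long).

**Steps most likely to fail, with fallbacks**

Step 14 (bears the label Proposed new method). What may go wrong: ionisation of the trioxane at the peroxide bond C3–O2 in place of the ether bond, a lactone closure too slow for the strained five-membered transition state, or intermolecular reaction of the cation. The fallback uses known chemistry and forms the same carbon–carbon bond between two molecules. It sets out from 22: TMSOTf (or TiCl4) and 1-methoxy-1-(trimethylsilyloxy)ethene in CH2Cl2 at −78 °C (the known addition of a silyl ketene acetal to a cyclic peroxyacetal, here with attack anti to the departing bridge oxygen), followed by a desilylating work-up, should give the hydroxy ester methyl 2-[(3S,4S,6R)-4-hydroxy-6-(hydroxymethyl)-4-methyl-6-[(2R,5E,9E)-2-methyl-10-phenyldeca-5,9-dien-1-yl]-1,2-dioxan-3-yl]acetate F1. Its ester group is cis to the C4 hydroxyl, so it should lactonise with CSA in toluene and come back to the route at 26.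

Step 12. What may go wrong: participation of an acetal methoxy oxygen or of the tertiary hydroxyl in the epoxide opening, or partial loss of inversion through an open tertiary cation. The same detour also answers poor face selectivity in step 11. The fallback gives up the epoxide and builds the peroxide by halocyclisation, without face control at C6. It sets out from 19: acid-catalysed exchange with ethereal H2O2 (PPTS) should give the hydroperoxy acetal (2S,6R,9E,13E)-1-hydroperoxy-1-methoxy-2,6-dimethyl-4-methylidene-14-phenyltetradeca-9,13-dien-2-ol F2. N-Iodosuccinimide in CH2Cl2 should then close the 1,2-dioxane by 6-exo iodoperoxidation to (4S,6R)-6-(iodomethyl)-3-methoxy-4-methyl-6-[(2R,5E,9E)-2-methyl-10-phenyldeca-5,9-dien-1-yl]-1,2-dioxan-4-ol F3, together with its (4S,6S) epimer F4, which is removed by chromatography. F3 with 1-methoxy-1-(trimethylsilyloxy)ethene and TMSOTf (or TiCl4) at −78 °C should give methyl 2-[(3S,4S,6R)-4-hydroxy-6-(iodomethyl)-4-methyl-6-[(2R,5E,9E)-2-methyl-10-phenyldeca-5,9-dien-1-yl]-1,2-dioxan-3-yl]acetate F5, along with its (3R) epimer F6, which cannot lactonise and is separated. CSA in toluene should close F5 to the lactone, and the fallback comes back to the route at 28, before step 16.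

Step 16. What may go wrong: attack of the primary carbon radical on the neighbouring peroxide oxygen (ring-opening to a spiro-epoxide and an alkoxy radical) before hydrogen transfer. The fallback replaces the radical chain by an ionic hydride displacement. It sets out from the triflate 27 (made from 26 as in step 15): n-Bu4NBH4 in benzene/THF at rt should displace the primary triflate by hydride and comes back to the route at 29; no new compound is formed.

**Further compounds**

F1 | step 14 | methyl 2-[(3S,4S,6R)-4-hydroxy-6-(hydroxymethyl)-4-methyl-6-[(2R,5E,9E)-2-methyl-10-phenyldeca-5,9-dien-1-yl]-1,2-dioxan-3-yl]acetate | C[C@H](CC/C=C/CC/C=C/c1ccccc1)C[C@]1(CO)C[C@](C)(O)[C@H](CC(=O)OC)OO1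
F2 | step 12 | (2S,6R,9E,13E)-1-hydroperoxy-1-methoxy-2,6-dimethyl-4-methylidene-14-phenyltetradeca-9,13-dien-2-ol (both C1 epimers) | C[C@H](CC/C=C/CC/C=C/c1ccccc1)CC(=C)C[C@](C)(O)C(OC)OO
F3 | step 12 | (4S,6R)-6-(iodomethyl)-3-methoxy-4-methyl-6-[(2R,5E,9E)-2-methyl-10-phenyldeca-5,9-dien-1-yl]-1,2-dioxan-4-ol (both C3 epimers) | C[C@H](CC/C=C/CC/C=C/c1ccccc1)C[C@]1(CI)C[C@](C)(O)C(OC)OO1
F4 | step 12 | (4S,6S)-6-(iodomethyl)-3-methoxy-4-methyl-6-[(2R,5E,9E)-2-methyl-10-phenyldeca-5,9-dien-1-yl]-1,2-dioxan-4-ol (both C3 epimers) | C[C@H](CC/C=C/CC/C=C/c1ccccc1)C[C@@]1(CI)C[C@](C)(O)C(OC)OO1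
F5 | step 12 | methyl 2-[(3S,4S,6R)-4-hydroxy-6-(iodomethyl)-4-methyl-6-[(2R,5E,9E)-2-methyl-10-phenyldeca-5,9-dien-1-yl]-1,2-dioxan-3-yl]acetate | C[C@H](CC/C=C/CC/C=C/c1ccccc1)C[C@]1(CI)C[C@](C)(O)[C@H](CC(=O)OC)OO1
F6 | step 12 | methyl 2-[(3R,4S,6R)-4-hydroxy-6-(iodomethyl)-4-methyl-6-[(2R,5E,9E)-2-methyl-10-phenyldeca-5,9-dien-1-yl]-1,2-dioxan-3-yl]acetate | C[C@H](CC/C=C/CC/C=C/c1ccccc1)C[C@]1(CI)C[C@](C)(O)[C@@H](CC(=O)OC)OO1
F0 | step 16 | none | none
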